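**Retrosynthetic overview**
1. Last events: fluoride removal of four silyl ethers, and conversion of an N-(quinolin-8-yl)amide on the quaternary ring carbon into the methyl ester.
2. Key disconnection: the bond between the benzylic CH2 on the quaternary carbon and the 4-hydroxy-3-prenylphenyl ring. It is made by amide-directed, palladium-catalysed C(sp3)–H arylation of a methyl group with an aryl iodide, so the whole hydroxy(prenyl)benzyl arm is placed on a CH3 that originates from pyruvate.
3. Enabling feature: the quaternary carbon C5 of the furanone ring bears both this CH3/CH2 and a carboxyl carbon (1,3-relationship) and has no hydrogen. A bidentate amide at that carboxyl therefore holds palladium in a five-membered palladacycle at the methyl C–H, and C5 can neither epimerise nor lose a β-hydrogen.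
4. Only one ring is made, the butenolide (O1–C5). It and the (R) centre at C5 come from a chiral copper bis(oxazoline)-catalysed cross-aldol addition of an arylpyruvate to allyl pyruvate, followed by lactonisation; both benzene rings are bought.
5. The arylpyruvate comes from 3-bromo-4,5-dihydroxybenzaldehyde (silylation, Stille prenylation, Horner–Wadsworth–Emmons olefination); the aryl iodide comes from 4-iodophenol (ortho-C-prenylation, silylation).

Key step: step 11

Numbering and abbreviations: butenolide numbering is O1, C2 (lactone C=O), C3 (enol carbon), C4 (catechol-bearing carbon), C5 (quaternary carbon; it is C2 in the systematic 2,5-dihydrofuran-2-carboxylate names). ArB = 3,4-bis[(tert-butyldimethylsilyl)oxy]-5-(3-methylbut-2-en-1-yl)phenyl; ArA = 4-[(tert-butyldimethylsilyl)oxy]-3-(3-methylbut-2-en-1-yl)phenyl; TBS = tert-butyldimethylsilyl; TIPS = tri(propan-2-yl)silyl.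

Remark (assumption): the silyloxy-phosphonate used in step 3 is taken as a purchasable olefination reagent; keto esters and the 3-hydroxybutenolide are each drawn as one tautomer.

**Step 1**
Reactants: 1 3-bromo-4,5-dihydroxybenzaldehyde
Product: 2 3-bromo-4,5-bis(TBS-oxy)benzaldehyde
Conditions: TBSCl (2.4 equiv), imidazole (5 equiv), DMF, rt
Reagents that add atoms: tert-butyldimethylsilyl chloride, CC(C)(C)[Si](C)(C)Cl
Why: Silyl ether formation on both phenols protects the catechol through the organometallic and basic steps and allows release at the end with fluoride instead of acid.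

**Step 2**
Reactants: 2 3-bromo-4,5-bis(TBS-oxy)benzaldehyde
Product: 3 3,4-bis(TBS-oxy)-5-(3-methylbut-2-en-1-yl)benzaldehyde (ArB–CHO)
Conditions: tributyl(3-methylbut-2-en-1-yl)stannane (1.3 equiv), Pd(PPh3)4 (5 mol %), toluene, 100 °C, degassed
Reagents that add atoms: tributyl(3-methylbut-2-en-1-yl)stannane, CCCC[Sn](CCCC)(CCCC)CC=C(C)C
Why: Stille coupling transfers the prenyl group from tin to the aryl bromide at the unsubstituted allyl terminus, the usual outcome with this catalyst, under neutral conditions that leave the aldehyde and the silyl ethers alone.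

**Step 3**
Reactants: 3 ArB–CHO; 4 methyl 2-(TBS-oxy)-2-(dimethoxyphosphoryl)acetate
Product: 6 methyl 3-(ArB)-2-oxopropanoate, via silyl enol ether 5 (not isolated)
Conditions: LiN(SiMe3)2 (1.05 equiv), THF, −78 °C to rt; then Et3N·3HF (1.5 equiv), THF, 0 °C
Reagents that add atoms: none
Why: Horner–Wadsworth–Emmons olefination gives the silyl enol ether of the α-keto ester (E/Z mixture, both converge), and amine–HF cleaves this enol silyl ether much faster than the two aryl silyl ethers, releasing the arylpyruvate without base.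

**Step 4**
Reactants: 7 pyruvic acid
Product: 8 prop-2-en-1-yl 2-oxopropanoate (allyl pyruvate)
Conditions: allyl alcohol (3 equiv), p-TsOH·H2O (2 mol %), cyclohexane, reflux with azeotropic removal of water; distillation
Reagents that add atoms: prop-2-en-1-ol (allyl alcohol), C=CCO
Why: Fischer esterification; the allyl ester is chosen because zerovalent palladium later removes it under neutral conditions.

**Step 5**
Reactants: 6 methyl 3-(ArB)-2-oxopropanoate; 8 allyl pyruvate
Product: 10 allyl (2R)-3-(ArB)-4-hydroxy-2-methyl-5-oxo-2,5-dihydrofuran-2-carboxylate, via aldol adduct 9 (not isolated)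
Conditions: Cu(OTf)2 (10 mol %), (R,R)-t-Bu-box [2,2'-(propane-2,2-diyl)bis((4R)-4-tert-butyl-4,5-dihydrooxazole)] (11 mol %), N,N-dimethylaniline (10 mol %), 8 (3 equiv), slow addition of 6, CH2Cl2/Et2O, −20 °C to rt; then SiO2, CH2Cl2, rt to complete lactonisation
Reagents that add atoms: none
Why: Direct catalytic asymmetric aldol addition of the enol of the more acidic arylpyruvate to the ketone of the pyruvate ester, which is bound as a five-membered chelate to the chiral copper bis(oxazoline) Lewis acid (a reaction type established for pyruvate esters), followed by lactonisation of the tertiary alcohol onto the keto-ester carbonyl; the (R,R)-ligand is chosen so that, by the chelate model, the enol attacks the Re face of the ketone (priorities O > CO2allyl > CH3), which gives (R) at the new quaternary carbon, the sense being confirmed on the first batch and reversed with the (S,S)-ligand if needed.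

**Step 6**
Reactants: 10 allyl (2R)-3-(ArB)-4-hydroxy-2-methyl-5-oxo-2,5-dihydrofuran-2-carboxylate
Product: 11 allyl (2R)-3-(ArB)-2-methyl-5-oxo-4-(TIPS-oxy)-2,5-dihydrofuran-2-carboxylate
Conditions: TIPSOTf (1.2 equiv), 2,6-lutidine (2 equiv), CH2Cl2, −78 to 0 °C
Reagents that add atoms: tri(propan-2-yl)silyl trifluoromethanesulfonate, CC(C)[Si](C(C)C)(C(C)C)OS(=O)(=O)C(F)(F)F
Why: O-silylation of the acidic enol blocks the enol oxygen for the acylation and C–H activation steps and removes the 3-oxo tautomer through which ring opening and retro-aldol loss of configuration would run.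

**Step 7**
Reactants: 11 allyl (2R)-3-(ArB)-2-methyl-5-oxo-4-(TIPS-oxy)-2,5-dihydrofuran-2-carboxylate
Product: 12 (2R)-3-(ArB)-2-methyl-5-oxo-4-(TIPS-oxy)-2,5-dihydrofuran-2-carboxylic acid
Conditions: Pd(PPh3)4 (3 mol %), morpholine (3 equiv), THF, rt; cold pH 4 buffer work-up; used at once
Reagents that add atoms: none
Why: Tsuji–Trost-type deallylation, in which zerovalent palladium ionises the allyl ester and morpholine traps the allyl group, leaves the lactone, the silyl ethers and the carbon-bound prenyl groups untouched.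

**Step 8**
Reactants: 12 (2R)-3-(ArB)-2-methyl-5-oxo-4-(TIPS-oxy)-2,5-dihydrofuran-2-carboxylic acid
Product: 14 (2R)-3-(ArB)-2-methyl-5-oxo-N-(quinolin-8-yl)-4-(TIPS-oxy)-2,5-dihydrofuran-2-carboxamide, via acid chloride 13 (not isolated)
Conditions: 1-chloro-N,N,2-trimethylprop-1-en-1-amine (1.2 equiv), CH2Cl2, 0 °C to rt; then quinolin-8-amine (1.3 equiv), pyridine (3 equiv), DMAP (10 mol %), 0 °C to rt
Reagents that add atoms: quinolin-8-amine (8-aminoquinoline), Nc1cccc2cccnc12; 1-chloro-N,N,2-trimethylprop-1-en-1-amine, CC(C)=C(Cl)N(C)C (supplies the chlorine of 13 only)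
Why: Amide formation through an acid chloride made under neutral conditions with an α-chloroenamine suits the hindered quaternary acid and the weakly nucleophilic aminoquinoline, and C5, having no hydrogen, cannot epimerise.

**Step 9**
Reactants: 15 4-iodophenol
Product: 16 4-iodo-2-(3-methylbut-2-en-1-yl)phenol
Conditions: NaH (1.1 equiv), toluene, 0 °C; 1-bromo-3-methylbut-2-ene (1.0 equiv), rt
Reagents that add atoms: 1-bromo-3-methylbut-2-ene (prenyl bromide), CC(C)=CCBr
Why: ortho-C-Alkylation of a sodium phenoxide in a non-polar solvent, where the tight ion pair directs the allylic bromide to the ortho carbon and iodine blocks the para position.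

**Step 10**
Reactants: 16 4-iodo-2-(3-methylbut-2-en-1-yl)phenol
Product: 17 tert-butyl[4-iodo-2-(3-methylbut-2-en-1-yl)phenoxy]dimethylsilane (ArA–I)
Conditions: TBSCl (1.2 equiv), imidazole (2.5 equiv), DMF, rt
Reagents that add atoms: tert-butyldimethylsilyl chloride, CC(C)(C)[Si](C)(C)Cl
Why: Silyl ether formation masks the phenol, which would otherwise bind palladium and silver in the key step, with the same fluoride-labile group used elsewhere.

**Step 11**
Reactants: 14 (2R)-3-(ArB)-2-methyl-5-oxo-N-(quinolin-8-yl)-4-(TIPS-oxy)-2,5-dihydrofuran-2-carboxamide; 17 ArA–I (2.5 equiv)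
Product: 18 (2R)-2-[(ArA)methyl]-3-(ArB)-5-oxo-N-(quinolin-8-yl)-4-(TIPS-oxy)-2,5-dihydrofuran-2-carboxamide
Conditions: Pd(OAc)2 (10 mol %), AgOAc (1.5 equiv), tert-amyl alcohol, 80 °C, argon, dark
Reagents that add atoms: none
Why: The deprotonated amide nitrogen and the quinoline nitrogen bind Pd(OAc)2 as an N,N-chelate, and acetate-assisted concerted metalation–deprotonation at the C5 methyl, the only C–H bond that can close a five-membered palladacycle, gives an alkyl complex of divalent palladium; oxidative addition of aryl iodide 17 to tetravalent palladium and C–C reductive elimination then form the CH2–aryl bond, while AgOAc removes iodide and returns acetate. The closest known reaction type is the 8-aminoquinoline-directed β-methyl arylation of α,α-disubstituted propanamides, including α-oxygenated (lactic-acid-type) ones, with aryl iodides. No ring is closed and no stereocentre is formed: the (R) centre at C5 is quaternary and none of its bonds is broken, so its configuration is carried over unchanged. The step needs site selectivity for the methyl over every other C–H bond and mono- over diarylation; the first is secured by palladacycle size (C4 has no hydrogen and the aryl ortho C–H bonds would require a seven-membered ring), the second by the much slower activation of the new, hindered benzylic CH2. Lactone opening by β-oxygen elimination is disfavoured because the C5–O1 bond cannot become periplanar to the C–Pd bond inside the rigid bicyclic palladacycle, and the trisubstituted prenyl alkenes and the tetrasubstituted ring alkene are poor partners for insertion into the aryl–palladium bond.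

**Step 12**
Reactants: 18 (2R)-2-[(ArA)methyl]-3-(ArB)-5-oxo-N-(quinolin-8-yl)-4-(TIPS-oxy)-2,5-dihydrofuran-2-carboxamide
Product: 19 methyl (2R)-2-[(ArA)methyl]-3-(ArB)-5-oxo-4-(TIPS-oxy)-2,5-dihydrofuran-2-carboxylate
Conditions: Ni(tmhd)2 [nickel bis(2,2,6,6-tetramethylheptane-3,5-dionate)] (15 mol %), MeOH, 100 °C, sealed tube
Reagents that add atoms: methanol, CO
Why: Nickel-catalysed alcoholysis of the N,N-chelating 8-aminoquinoline amide gives the methyl ester under neutral conditions that touch neither C5 nor the alkenes, and any silyl ether lost here is of no consequence because step 13 removes them all.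

**Step 13**
Reactants: 19 methyl (2R)-2-[(ArA)methyl]-3-(ArB)-5-oxo-4-(TIPS-oxy)-2,5-dihydrofuran-2-carboxylate
Product: 20 methyl (2R)-3-[3,4-dihydroxy-5-(3-methylbut-2-en-1-yl)phenyl]-4-hydroxy-2-{[4-hydroxy-3-(3-methylbut-2-en-1-yl)phenyl]methyl}-5-oxo-2,5-dihydrofuran-2-carboxylate (target)
Conditions: Bu4NF (5 equiv), AcOH (5 equiv), THF, 0 °C to rt, argon; pH 5 work-up
Reagents that add atoms: none
Why: Fluoride-mediated desilylation buffered with acetic acid frees the three phenols and the enol without acid strong enough to cyclise the ortho-prenyl phenols to chromans and without base strong enough to open the lactone.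

**Compound list**
1 | 3-bromo-4,5-dihydroxybenzaldehyde | O=Cc1cc(O)c(O)c(Br)c1 | starting material
2 | 3-bromo-4,5-bis[(tert-butyldimethylsilyl)oxy]benzaldehyde | O=Cc1cc(O[Si](C)(C)C(C)(C)C)c(O[Si](C)(C)C(C)(C)C)c(Br)c1 | intermediate
3 | 3,4-bis[(tert-butyldimethylsilyl)oxy]-5-(3-methylbut-2-en-1-yl)benzaldehyde | O=Cc1cc(O[Si](C)(C)C(C)(C)C)c(O[Si](C)(C)C(C)(C)C)c(CC=C(C)C)c1 | intermediate
4 | methyl 2-[(tert-butyldimethylsilyl)oxy]-2-(dimethoxyphosphoryl)acetate | COC(=O)C(O[Si](C)(C)C(C)(C)C)P(=O)(OC)OC | starting material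
5 | methyl (2Z)-3-{3,4-bis[(tert-butyldimethylsilyl)oxy]-5-(3-methylbut-2-en-1-yl)phenyl}-2-[(tert-butyldimethylsilyl)oxy]prop-2-enoate (Z drawn; E/Z mixture expected) | COC(=O)/C(O[Si](C)(C)C(C)(C)C)=C/c1cc(O[Si](C)(C)C(C)(C)C)c(O[Si](C)(C)C(C)(C)C)c(CC=C(C)C)c1 | intermediate (not isolated)
6 | methyl 3-{3,4-bis[(tert-butyldimethylsilyl)oxy]-5-(3-methylbut-2-en-1-yl)phenyl}-2-oxopropanoate (keto form drawn) | COC(=O)C(=O)Cc1cc(O[Si](C)(C)C(C)(C)C)c(O[Si](C)(C)C(C)(C)C)c(CC=C(C)C)c1 | intermediate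
7 | pyruvic acid | CC(=O)C(=O)O | starting material
8 | prop-2-en-1-yl 2-oxopropanoate | CC(=O)C(=O)OCC=C | intermediate
9 | 1-(prop-2-en-1-yl) 5-methyl (2R)-3-{3,4-bis[(tert-butyldimethylsilyl)oxy]-5-(3-methylbut-2-en-1-yl)phenyl}-2-hydroxy-2-methyl-4-oxopentanedioate (both C3 epimers) | C=CCOC(=O)[C@](C)(O)C(c1cc(O[Si](C)(C)C(C)(C)C)c(O[Si](C)(C)C(C)(C)C)c(CC=C(C)C)c1)C(=O)C(=O)OC | intermediate (not isolated)
10 | prop-2-en-1-yl (2R)-3-{3,4-bis[(tert-butyldimethylsilyl)oxy]-5-(3-methylbut-2-en-1-yl)phenyl}-4-hydroxy-2-methyl-5-oxo-2,5-dihydrofuran-2-carboxylate | C=CCOC(=O)[C@]1(C)OC(=O)C(O)=C1c1cc(O[Si](C)(C)C(C)(C)C)c(O[Si](C)(C)C(C)(C)C)c(CC=C(C)C)c1 | intermediate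
11 | prop-2-en-1-yl (2R)-3-{3,4-bis[(tert-butyldimethylsilyl)oxy]-5-(3-methylbut-2-en-1-yl)phenyl}-2-methyl-5-oxo-4-{[tri(propan-2-yl)silyl]oxy}-2,5-dihydrofuran-2-carboxylate | C=CCOC(=O)[C@]1(C)OC(=O)C(O[Si](C(C)C)(C(C)C)C(C)C)=C1c1cc(O[Si](C)(C)C(C)(C)C)c(O[Si](C)(C)C(C)(C)C)c(CC=C(C)C)c1 | intermediate
12 | (2R)-3-{3,4-bis[(tert-butyldimethylsilyl)oxy]-5-(3-methylbut-2-en-1-yl)phenyl}-2-methyl-5-oxo-4-{[tri(propan-2-yl)silyl]oxy}-2,5-dihydrofuran-2-carboxylic acid | OC(=O)[C@]1(C)OC(=O)C(O[Si](C(C)C)(C(C)C)C(C)C)=C1c1cc(O[Si](C)(C)C(C)(C)C)c(O[Si](C)(C)C(C)(C)C)c(CC=C(C)C)c1 | intermediate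
13 | (2R)-3-{3,4-bis[(tert-butyldimethylsilyl)oxy]-5-(3-methylbut-2-en-1-yl)phenyl}-2-methyl-5-oxo-4-{[tri(propan-2-yl)silyl]oxy}-2,5-dihydrofuran-2-carbonyl chloride | ClC(=O)[C@]1(C)OC(=O)C(O[Si](C(C)C)(C(C)C)C(C)C)=C1c1cc(O[Si](C)(C)C(C)(C)C)c(O[Si](C)(C)C(C)(C)C)c(CC=C(C)C)c1 | intermediate (not isolated)
14 | (2R)-3-{3,4-bis[(tert-butyldimethylsilyl)oxy]-5-(3-methylbut-2-en-1-yl)phenyl}-2-methyl-5-oxo-N-(quinolin-8-yl)-4-{[tri(propan-2-yl)silyl]oxy}-2,5-dihydrofuran-2-carboxamide | O=C(Nc1cccc2cccnc12)[C@]1(C)OC(=O)C(O[Si](C(C)C)(C(C)C)C(C)C)=C1c1cc(O[Si](C)(C)C(C)(C)C)c(O[Si](C)(C)C(C)(C)C)c(CC=C(C)C)c1 | intermediate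
15 | 4-iodophenol | Oc1ccc(I)cc1 | starting material
16 | 4-iodo-2-(3-methylbut-2-en-1-yl)phenol | CC(C)=CCc1cc(I)ccc1O | intermediate
17 | tert-butyl[4-iodo-2-(3-methylbut-2-en-1-yl)phenoxy]dimethylsilane | CC(C)=CCc1cc(I)ccc1O[Si](C)(C)C(C)(C)C | intermediate
18 | (2R)-3-{3,4-bis[(tert-butyldimethylsilyl)oxy]-5-(3-methylbut-2-en-1-yl)phenyl}-2-({4-[(tert-butyldimethylsilyl)oxy]-3-(3-methylbut-2-en-1-yl)phenyl}methyl)-5-oxo-N-(quinolin-8-yl)-4-{[tri(propan-2-yl)silyl]oxy}-2,5-dihydrofuran-2-carboxamide | O=C(Nc1cccc2cccnc12)[C@]1(Cc2ccc(O[Si](C)(C)C(C)(C)C)c(CC=C(C)C)c2)OC(=O)C(O[Si](C(C)C)(C(C)C)C(C)C)=C1c1cc(O[Si](C)(C)C(C)(C)C)c(O[Si](C)(C)C(C)(C)C)c(CC=C(C)C)c1 | intermediate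
19 | methyl (2R)-3-{3,4-bis[(tert-butyldimethylsilyl)oxy]-5-(3-methylbut-2-en-1-yl)phenyl}-2-({4-[(tert-butyldimethylsilyl)oxy]-3-(3-methylbut-2-en-1-yl)phenyl}methyl)-5-oxo-4-{[tri(propan-2-yl)silyl]oxy}-2,5-dihydrofuran-2-carboxylate | COC(=O)[C@]1(Cc2ccc(O[Si](C)(C)C(C)(C)C)c(CC=C(C)C)c2)OC(=O)C(O[Si](C(C)C)(C(C)C)C(C)C)=C1c1cc(O[Si](C)(C)C(C)(C)C)c(O[Si](C)(C)C(C)(C)C)c(CC=C(C)C)c1 | intermediate
20 | methyl (2R)-3-[3,4-dihydroxy-5-(3-methylbut-2-en-1-yl)phenyl]-4-hydroxy-2-{[4-hydroxy-3-(3-methylbut-2-en-1-yl)phenyl]methyl}-5-oxo-2,5-dihydrofuran-2-carboxylate | COC(=O)[C@]1(Cc2ccc(O)c(CC=C(C)C)c2)OC(=O)C(O)=C1c1cc(O)c(O)c(CC=C(C)C)c1 | target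

**Step count**
Total steps: 13. Longest linear sequence: 10 steps (1, 2, 3, 5, 6, 7, 8, 11, 12, 13).

**Steps most likely to fail**

Step 11. C–H palladation at the congested methyl may be slower than palladium-mediated reactions at the two trisubstituted alkenes, or the alkylpalladium intermediate may open the lactone by β-oxygen elimination. The fallback sets out from 17 and 6 and returns at 20; it builds the benzyl arm before the ring and gives up the common late intermediate.
- Iodide 17 is converted by iodine–magnesium exchange (i-PrMgCl·LiCl, THF, −20 °C) and DMF into 4-[(tert-butyldimethylsilyl)oxy]-3-(3-methylbut-2-en-1-yl)benzaldehyde F1.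
- The step 3 protocol with 4 gives, through methyl (2Z)-2-[(tert-butyldimethylsilyl)oxy]-3-{4-[(tert-butyldimethylsilyl)oxy]-3-(3-methylbut-2-en-1-yl)phenyl}prop-2-enoate F2, the keto ester methyl 3-{4-[(tert-butyldimethylsilyl)oxy]-3-(3-methylbut-2-en-1-yl)phenyl}-2-oxopropanoate F3.
- Keto ester 6 is silylated (Me3SiCl, Et3N) to methyl (2Z)-3-{3,4-bis[(tert-butyldimethylsilyl)oxy]-5-(3-methylbut-2-en-1-yl)phenyl}-2-[(trimethylsilyl)oxy]prop-2-enoate F4.
- Mukaiyama aldol addition of F4 to the ketone of F3 under Cu(OTf)2/(R,R)-t-Bu-box gives dimethyl (2R)-3-{3,4-bis[(tert-butyldimethylsilyl)oxy]-5-(3-methylbut-2-en-1-yl)phenyl}-2-({4-[(tert-butyldimethylsilyl)oxy]-3-(3-methylbut-2-en-1-yl)phenyl}methyl)-4-oxo-2-[(trimethylsilyl)oxy]pentanedioate F5.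
- Dilute HCl in THF removes the trimethylsilyl group, and the tertiary alcohol lactonises to methyl (2R)-3-{3,4-bis[(tert-butyldimethylsilyl)oxy]-5-(3-methylbut-2-en-1-yl)phenyl}-2-({4-[(tert-butyldimethylsilyl)oxy]-3-(3-methylbut-2-en-1-yl)phenyl}methyl)-4-hydroxy-5-oxo-2,5-dihydrofuran-2-carboxylate F6.
- The step 13 conditions convert F6 into 20.

Step 5. The enol of 6 may add to a second molecule of 6, or 8 may add to itself, faster than the cross reaction; reversible addition before lactonisation may also erode facial selectivity. The fallback sets out from 6 and returns at 10; it fixes the donor and acceptor roles beforehand.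
- Keto ester 6 is converted into its enol silane, methyl (2Z)-3-{3,4-bis[(tert-butyldimethylsilyl)oxy]-5-(3-methylbut-2-en-1-yl)phenyl}-2-[(trimethylsilyl)oxy]prop-2-enoate F4.
- F4 is added to 8 in a Mukaiyama aldol reaction under the same chiral copper Lewis acid, the reaction type for which pyruvate esters are the standard acceptors. This gives 1-(prop-2-en-1-yl) 5-methyl (2R)-3-{3,4-bis[(tert-butyldimethylsilyl)oxy]-5-(3-methylbut-2-en-1-yl)phenyl}-2-methyl-4-oxo-2-[(trimethylsilyl)oxy]pentanedioate F7.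
- Dilute HCl in THF desilylates F7, which lactonises to 10.

Step 12. Methanol may fail to attack the hindered amide carbonyl next to the quaternary carbon, while prolonged heating solvolyses silyl ethers and exposes the lactone instead. The fallback sets out from 18 and returns at 19; it uses stoichiometric activation in place of catalytic alcoholysis.
- The amide is acylated on nitrogen (Boc2O, DMAP, MeCN, rt) to tert-butyl N-{[(2R)-3-{3,4-bis[(tert-butyldimethylsilyl)oxy]-5-(3-methylbut-2-en-1-yl)phenyl}-2-({4-[(tert-butyldimethylsilyl)oxy]-3-(3-methylbut-2-en-1-yl)phenyl}methyl)-5-oxo-4-{[tri(propan-2-yl)silyl]oxy}-2,5-dihydrofuran-2-yl]carbonyl}-N-(quinolin-8-yl)carbamate F8.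
- The twisted imide of F8 is cleaved by LiOMe in MeOH/THF at 0 °C to give 19; any aryl silyl ether lost in this step is removed anyway in step 13.

**Further compounds**
F1 | step 11 | 4-[(tert-butyldimethylsilyl)oxy]-3-(3-methylbut-2-en-1-yl)benzaldehyde | O=Cc1ccc(O[Si](C)(C)C(C)(C)C)c(CC=C(C)C)c1
F2 | step 11 | methyl (2Z)-2-[(tert-butyldimethylsilyl)oxy]-3-{4-[(tert-butyldimethylsilyl)oxy]-3-(3-methylbut-2-en-1-yl)phenyl}prop-2-enoate | COC(=O)/C(O[Si](C)(C)C(C)(C)C)=C/c1ccc(O[Si](C)(C)C(C)(C)C)c(CC=C(C)C)c1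
F3 | step 11 | methyl 3-{4-[(tert-butyldimethylsilyl)oxy]-3-(3-methylbut-2-en-1-yl)phenyl}-2-oxopropanoate | COC(=O)C(=O)Cc1ccc(O[Si](C)(C)C(C)(C)C)c(CC=C(C)C)c1
F4 | step 11 | methyl (2Z)-3-{3,4-bis[(tert-butyldimethylsilyl)oxy]-5-(3-methylbut-2-en-1-yl)phenyl}-2-[(trimethylsilyl)oxy]prop-2-enoate | COC(=O)/C(O[Si](C)(C)C)=C/c1cc(O[Si](C)(C)C(C)(C)C)c(O[Si](C)(C)C(C)(C)C)c(CC=C(C)C)c1
F5 | step 11 | dimethyl (2R)-3-{3,4-bis[(tert-butyldimethylsilyl)oxy]-5-(3-methylbut-2-en-1-yl)phenyl}-2-({4-[(tert-butyldimethylsilyl)oxy]-3-(3-methylbut-2-en-1-yl)phenyl}methyl)-4-oxo-2-[(trimethylsilyl)oxy]pentanedioate | COC(=O)[C@](Cc1ccc(O[Si](C)(C)C(C)(C)C)c(CC=C(C)C)c1)(O[Si](C)(C)C)C(c1cc(O[Si](C)(C)C(C)(C)C)c(O[Si](C)(C)C(C)(C)C)c(CC=C(C)C)c1)C(=O)C(=O)OC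
F6 | step 11 | methyl (2R)-3-{3,4-bis[(tert-butyldimethylsilyl)oxy]-5-(3-methylbut-2-en-1-yl)phenyl}-2-({4-[(tert-butyldimethylsilyl)oxy]-3-(3-methylbut-2-en-1-yl)phenyl}methyl)-4-hydroxy-5-oxo-2,5-dihydrofuran-2-carboxylate | COC(=O)[C@]1(Cc2ccc(O[Si](C)(C)C(C)(C)C)c(CC=C(C)C)c2)OC(=O)C(O)=C1c1cc(O[Si](C)(C)C(C)(C)C)c(O[Si](C)(C)C(C)(C)C)c(CC=C(C)C)c1
F7 | step 5 | 1-(prop-2-en-1-yl) 5-methyl (2R)-3-{3,4-bis[(tert-butyldimethylsilyl)oxy]-5-(3-methylbut-2-en-1-yl)phenyl}-2-methyl-4-oxo-2-[(trimethylsilyl)oxy]pentanedioate | C=CCOC(=O)[C@](C)(O[Si](C)(C)C)C(c1cc(O[Si](C)(C)C(C)(C)C)c(O[Si](C)(C)C(C)(C)C)c(CC=C(C)C)c1)C(=O)C(=O)OC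
F8 | step 12 | tert-butyl N-{[(2R)-3-{3,4-bis[(tert-butyldimethylsilyl)oxy]-5-(3-methylbut-2-en-1-yl)phenyl}-2-({4-[(tert-butyldimethylsilyl)oxy]-3-(3-methylbut-2-en-1-yl)phenyl}methyl)-5-oxo-4-{[tri(propan-2-yl)silyl]oxy}-2,5-dihydrofuran-2-yl]carbonyl}-N-(quinolin-8-yl)carbamate | CC(C)(C)OC(=O)N(c1cccc2cccnc12)C(=O)[C@]1(Cc2ccc(O[Si](C)(C)C(C)(C)C)c(CC=C(C)C)c2)OC(=O)C(O[Si](C(C)C)(C(C)C)C(C)C)=C1c1cc(O[Si](C)(C)C(C)(C)C)c(O[Si](C)(C)C(C)(C)C)c(CC=C(C)C)c1
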